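All constants are made up; what happens was integrated by code.

Count the rings first.

first end groups 0.65 M; second end groups 0.650 M (in portions, 4); time 2.0 h; the portions of second end groups follow each other after 6.0 s, the first at the start

    first end groups + second end groups → links (k1 = 0.0244 M⁻¹ s⁻¹)
    first end groups + second end groups → rings, rate k2*[first end groups] as long as [second end groups] is above zero (k2 = 0.0161 s⁻¹)
    2 second end groups → homo dimer (k3 = 0.00125 M⁻¹ s⁻¹)

1. which holds at 2.0 h: what has brought the reaction to rest, or that it has not come to rest (the second end groups has run out first / it is still moving)
2. share of the first end groups used up at 2.0 h
3. links at 2.0 h, in percent of the first end groups charged
4. rings at 2.0 h, in percent of the first end groups charged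

- a step written with two of one species runs at k times the square of its concentration and takes two of it each time
- the reaction counts as stopped when no species that holds the first end groups changes by six tenths of a point or more over the second half of the time
- run time (flask): 2.0 h

Minutes of the meeting on this flask.

The first speaker opened with the branch. The link step and the ring step each take one first and one second end group, so links form against rings as b/κ at any moment. Here b is the second end groups as a fraction of their charge, and κ, the ring constant over the link constant times that charge, is the crossover fraction, a selectivity factor, with value 1.02.

The second speaker removed time from this. Each unit of rings costs one plus b/κ units of second end groups, so, homo dimer neglected and the second end groups used to the last, the ring fraction of their charge is κ times the logarithm of one plus the reciprocal of κ. That gives 69.6% for a single shot. If each of the 4 portions were consumed before the next came, it would give 89.4%.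

The third speaker counted half-lives. The ring half-life of first end groups, ln(2) over the ring constant, is 0.718 min, and the feed lasts 0.300 min, which is shorter, so the portions pile up.

The secretary's own reckoning: with equal charges, the second end groups are the limiting reagent once homo dimer takes its share, and rings lie between the two figures, nearer the lower.

The forecast was then read: the second end groups has run out first, conversion 98.1%, links 23.3%, rings 74.8%. Its grounds: "Rings win because their rate is first order and does not depend on the second end groups' concentration".

The simulation gives: the second end groups has run out first, with 0% of them left; conversion 98.1%, links 23.1%, rings 75.0%.

With equal charges and κ at 1.02, this flask's rings stand above the single-shot 69.6% and below 89.4%. The ring step has the largest single effect on conversion in this flask: with that step struck out, conversion goes from 98.1% to 92.5%. In the neighbour flask with 2.6 M of first end groups, the same κ applies, and rings are 22.3% of that charge, which is 89.3% of the second end group charge, beside the 89.4% reckoned for portions consumed one by one.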